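Locants follow carotenoid numbering (ring carbons C1–C6, exocyclic C7, primes for the furanoid half). TBS = tert-butyldimethylsilyl.

## Structural features

The target is (3S,5R,6R,3'S,5'R,8'S)-5',8'-epoxy-5,6,5',8'-tetrahydro-β,β-carotene-3,5,6,3'-tetrol. Ring A is a cyclohexane (C1–C6) carrying 3-OH, 5-OH and 6-OH. It is joined through C6 to an all-E octaene (C7 to C9', four methyl branches). The chain ends at C8' of ring C, a 2,5-dihydrofuran (oxygen between C5' and C8', C6'=C7') fused along C5'–C6' to ring B, a cyclohexane with 3'-OH.

There are six stereocentres. C5 and C6 are adjacent tertiary carbinols, trans to each other, with 6-OH cis and 5-OH trans to 3-OH. C3' and C5' sit in ring B, and C8' in ring C is separated from ring A by the whole polyene.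

The fragile parts are the polyene (light, oxygen, acid, E/Z drift), the tertiary allylic C6–OH (ionises in acid) and ring C (C8' is allylic and α to oxygen, so acid epimerises it).

The real difficulty is the trans C5/C6 diol wedged between the gem-dimethyl carbon C1 and C4. A syn dihydroxylation cannot give it, and an external nucleophile has no bias for the right carbon of a tetrasubstituted oxirane. Next come control of C8' and the union of two acid-labile ends.

The key step exploits C7, the one carbon on C6 that lies outside ring A. As an allylic CH2OH it steers epoxidation of C5=C6. As a tert-butyl carbonate it carries an oxygen to C5 from the face opposite the oxirane.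

## Logic of the disconnections

**37 ⇒ 36.** The two O–Si bonds at C3 and C3' are cut last. One fluoride step then frees both secondary alcohols, and nothing acidic touches the finished polyene, the C6 carbinol or C8'. The forward step must be fluoride-based and non-acidic.

**36 ⇒ 25 + 35.** The C11=C12 bond is cut. This splits C40 into C15 and C25 at a disubstituted double bond whose Z isomer is strained and reverts to E. The forward Wittig must tolerate two free tertiary hydroxyls in 25 and use only a weak alkoxide base.

**35 ⇒ 33 + 34.** The C11'=C12' bond is cut. 34 is a symmetrical, purchasable C10 unit, so the whole central chain costs no steps. The forward step must stop at mono-olefination, which an excess of 34 secures.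

**25 ⇒ 21 ⇒ 20 ⇒ 17 + 18.** The C11–P bond is cut, then the ester is taken back, then C7=C8 is cut. This reduces the C15 half to the C10 aldehyde 17 and the purchasable C5 unit 18. The demands are phosphonium formation without acid (the C6 carbinol is tertiary and allylic) and an olefination of a hindered α,β-dihydroxy aldehyde with a weakly basic carbanion.

**17 ⇒ 16 ⇒ 15.** C7 is returned to the alcohol level and the two O–C(=O) bonds of the carbonate are re-formed. This ties O5 and O7 into one ring and leaves only C6–OH free. Forward, mild methanolysis and a non-cleaving oxidation of a primary/tertiary 1,2-diol are needed.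

**15 ⇒ 14 (key).** The C5–O bond is cut and the oxirane is restored between C5 and C6. The trans-diol problem becomes a face-selective epoxidation plus an intramolecular delivery. The demand is attack at C5, not C6, with clean inversion.

**14 ⇒ 12 ⇒ 10.** The O7–C(=O) bond is cut (13), then both oxirane C–O bonds (11). This leads back to an allylic alcohol with one stereocentre. The epoxidation must place oxygen on the face of the C3 silyloxy group by reagent control.

**33 ⇒ 31 ⇒ 30 ⇒ 29 ⇒ 27 + 18; 27 ⇒ 26 ⇒ 10.** The C11'–P bond is cut. The O–C8' bond of ring C is cut and the oxygen is reconnected to C6' as an oxirane (30). Then C7'=C8' is cut (29 to 27 and 18), C7' is returned to the alcohol level (26) and the oxirane is removed (10). Both halves thus diverge from 10 through the two tartrate enantiomers. The demands are that C5' keeps its oxygen during ring-C formation and that the C8' epimers can be separated or recycled.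

**10 ⇒ 9 ⇒ 6 ⇒ 3 ⇒ 1.** The ester is taken back, the C6–C7 bond is cut (7, 8), then the enol C–O sulfonate bond (4) and the O–Si bond (2). This reaches 1, which supplies C3 and C3' from the chiral pool. The forward demand is a carbonylation of a hindered tetrasubstituted enol triflate.

## Other disconnections considered

**Alternative 1: singlet-oxygen cycloaddition across C3 and C6.**
- Cut: both the C3–O and C6–O bonds at once.
- Forward step: the achiral safranol silyl ether A1 takes up singlet oxygen (O2, rose bengal, light) across its diene termini to give the 2,3-dioxabicyclo[2.2.2]octene A2. O–O reduction then gives the cis-3,6-diol.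
- In favour: two C–O bonds and the cis C3/C6 relationship come in one concerted, suprafacial step from a cheap diene, with no metal and no C3 protecting group. On bond economy for this pair it is better than the chosen plan, and on reliability of the relative configuration it is equal.
- Against, here: A1 has no stereocentre, so A2 would form as a racemate and would need a resolution. C5 is still an alkene carbon, and its hydroxyl must then be placed trans to 6-OH at the more hindered end of C4=C5. Hydroxyl-directed oxidants would deliver to the wrong face. Ene reactions of the allylic methyl compete, and a peroxide has to be handled.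
- Comparison: the chosen plan takes C3 from the chiral pool, sets C6 by reagent control and sets C5 by stereospecific inversion. It is longer to the C3/C6 pair, but it solves the C5/C6 trans-diol, which this alternative leaves open.

**Alternative 2: allenol cycloisomerisation for ring C.**
- Cut: the O–C8' bond.
- Forward step: the (6'R)-allenol A3 is treated with Ph3PAuCl/AgBF4 (monovalent gold). The C5' hydroxyl adds to C8' and the C15 furanoid bis-silyl ether A4 forms with axis-to-centre chirality transfer.
- In favour: C8' is set stereospecifically under nearly neutral conditions. Step 17 of the chosen plan has little facial bias and relies on separation and recycling, so on C8' control this alternative is clearly better.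
- Against, here: A3 needs an alkyne homologation, a cross-coupling and a face-selective hydride SN2' reduction. Any leakage in the allene axis shows up at C8', and the Lewis-acidic metal can epimerise the allylic ether it has just made.
- Comparison: structurally it addresses ring C only, so it can replace steps 15–17 but not the carbonate step. Mechanistically both are stereospecific and equal in that respect. In step count it is about one step longer than the rearrangement but saves the epimer recycle. It is kept as the fallback for step 17.

**Alternative 3: methylalumination and Negishi coupling for C9 and C10–C11.**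
- Cut: the C9–CH3 and C10–C11 bonds.
- Forward step: the enyne A5 is treated with Me3Al/Cp2ZrCl2 (methyl to C9, aluminium to C10). The dienylalane is transmetalated with ZnCl2 and coupled under Pd(PPh3)4 (zerovalent palladium) with the iodo dienoate A6 to give the C20 pentaenoate A7.
- In favour: syn carbometalation fixes the C9=C10 geometry, and no phosphonium salt is needed. On geometric purity it is better than the olefination of step 10.
- Against, here: excess Me3Al is a strong Lewis acid next to a tertiary allylic C6–O bond. Both tertiary hydroxyls must be silylated first, A5 costs extra steps from 17, and A7 forces a C20 + C20 union with a longer furanoid partner.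
- Comparison: it creates no stereocentre, so the ring-A triol would still come from the carbonate step. The step count is equal at best. The chosen plan gets its chain from purchasable C5 and C10 units.

Key step: step 7

Remark on the chemistry: 1, 18 and 34 are taken as purchasable. The stereostructures of 14 and 15 were checked atom by atom against the target (oxirane oxygen cis to the C3 silyloxy group, inversion at C5, retention at C6) and are used as drawn. The chain is attached in C5 and C25 portions, not by one late olefination with a long polyenyl anion, because such an anion is ambident.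

## Route

Step 1
Reactants: 1 (4R,6R)-4-hydroxy-2,2,6-trimethylcyclohexanone; 2 tert-butyldimethylsilyl chloride
Product: 3 (4R,6R)-4-(tert-butyldimethylsilyloxy)-2,2,6-trimethylcyclohexanone
Conditions: TBSCl, imidazole, DMF, rt
Reagents that add atoms: tert-butyldimethylsilyl chloride 2, CC(C)(C)[Si](C)(C)Cl
Why: Silylation of an unhindered secondary alcohol; the C3 stereocentre of both halves comes from the chiral pool and is not touched again.

Step 2
Reactants: 3; 4 N-phenylbis(trifluoromethanesulfonimide)
Product: 6 (4R)-4-(tert-butyldimethylsilyloxy)-2,6,6-trimethylcyclohex-1-en-1-yl trifluoromethanesulfonate, via lithium enolate 5 (not isolated)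
Conditions: LiN(iPr)2, THF, −78 °C; then PhNTf2, −78 °C to rt
Reagents that add atoms: N-phenylbis(trifluoromethanesulfonimide) 4, O=S(=O)(N(c1ccccc1)S(=O)(=O)C(F)(F)F)C(F)(F)F
Why: Enol triflate formation; only C5–H is enolisable (C1 is quaternary), so one enolate forms and is O-sulfonylated. The methyl-bearing stereocentre of 1 is erased on purpose.

Step 3
Reactants: 6; 7 carbon monoxide; 8 methanol
Product: 9 methyl (4R)-4-(tert-butyldimethylsilyloxy)-2,6,6-trimethylcyclohex-1-ene-1-carboxylate
Conditions: CO (1 atm), MeOH, Et3N, Pd(PPh3)4 (cat., zerovalent palladium), DMF, 70 °C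
Reagents that add atoms: carbon monoxide 7, [C-]#[O+]; methanol 8, CO
Why: Palladium-catalysed alkoxycarbonylation of an enol triflate (oxidative addition, CO insertion, methanolysis) installs C7; the silyl ether is inert.

Step 4
Reactants: 9
Product: 10 [(4R)-4-(tert-butyldimethylsilyloxy)-2,6,6-trimethylcyclohex-1-en-1-yl]methanol
Conditions: iBu2AlH, CH2Cl2, −78 to 0 °C
Reagents that add atoms: none
Why: 1,2-Reduction of a hindered conjugated ester to the allylic alcohol by an aluminium hydride; no conjugate reduction is expected at a tetrasubstituted alkene.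

Step 5
Reactants: 10; 11 tert-butyl hydroperoxide
Product: 12 C10 syn-epoxy alcohol, (3S,5S,6S)-3-(tert-butyldimethylsilyloxy)-5,6-epoxide with CH2OH (C7) on C6 and the oxirane oxygen cis to the C3 silyloxy group
Conditions: Ti(OiPr)4, L-(+)-diethyl tartrate, tBuOOH, 4 Å sieves, CH2Cl2, −20 °C
Reagents that add atoms: tert-butyl hydroperoxide 11, CC(C)(C)OO
Why: Sharpless asymmetric epoxidation; the L-(+)-tartrate complex delivers oxygen in the same sense as with simple primary allylic alcohols, which makes C6 (S) and puts the oxirane on the face of the C3 silyloxy group. Reagent control has to override the modest intrinsic bias of the ring, so stoichiometric titanium and low temperature are used.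

Step 6
Reactants: 12; 13 di-tert-butyl dicarbonate
Product: 14 tert-butyl carbonate of 12 at O7, (3S,5S,6S)
Conditions: Boc2O, DMAP, Et3N, CH2Cl2, rt
Reagents that add atoms: di-tert-butyl dicarbonate 13, CC(C)(C)OC(=O)OC(=O)OC(C)(C)C
Why: DMAP-catalysed acylation of the only free hydroxyl; the oxirane and silyl ether are inert to these basic conditions.

Step 7
Reactants: 14
Product: 15 cis-fused 5,7-cyclic carbonate with free 6-OH, (3S,5R,6S)-3-(tert-butyldimethylsilyloxy)
Conditions: BF3·OEt2, CH2Cl2, −78 to −40 °C; Et3N quench
Reagents that add atoms: none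
Why: BF3 binds the oxirane oxygen, the C5–O bond lengthens and the carbonyl oxygen of the C7 carbonate attacks C5 from the rear; the resulting tert-butoxy dioxanylium ion sheds 2-methylpropene, which makes the closure irreversible. The closest known reaction type is the Lewis-acid opening of epoxy tert-butyl carbonates (and urethanes) by neighbouring-group participation to give cyclic carbonates with inversion. The one ring closed, the 1,3-dioxan-2-one, forms in a 6-endo-tet mode with respect to the oxirane (both oxirane carbons end up in the new ring) and is cis-fused to ring A because C7 and the new C5–O bond lie on the same face. The new C5 stereocentre is fixed by inversion, so it is dictated by the C6 configuration set in step 5: the tether hangs on the face opposite the oxirane oxygen and can only deliver there, while C6 keeps its oxygen with retention. The step needs C5 over C6 selectivity (C6 attack would give a five-membered spiro carbonate): C6 is neopentylic between quaternary C1 and C5 and is deactivated for C–O heterolysis by the C7 oxygen, whereas C5 is a methyl-bearing tertiary centre remote from that oxygen. The C3 silyloxy group sits on the oxirane face and cannot reach the rear of either carbon, so no bridged ether is expected. Low temperature and short contact should keep the TBS ether and outrun 1,2-shifts or proton loss at C5.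

Step 8
Reactants: 15; 8 methanol
Product: 16 (3S,5R,6S)-3-(tert-butyldimethylsilyloxy)-5,6,7-triol (5-OH trans to 6-OH and to the C3 silyloxy group)
Conditions: K2CO3, MeOH, rt
Reagents that add atoms: none
Why: Base-catalysed transesterification removes the carbonate as dimethyl carbonate; no C–O bond at a stereocentre is broken and the silyl ether survives.

Step 9
Reactants: 16
Product: 17 (3S,5R,6R)-3-(tert-butyldimethylsilyloxy)-5,6-dihydroxy C10 aldehyde (CHO = C7)
Conditions: SO3·pyridine, DMSO, iPr2NEt, CH2Cl2, 0 °C
Reagents that add atoms: none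
Why: Parikh–Doering oxidation takes only the primary alcohol; a sulfonium-based oxidant does not cleave the 1,2-diol and tertiary hydroxyls cannot be oxidised. The aldehyde has no α-hydrogen.

Step 10
Reactants: 17; 18 ethyl (E)-4-(diethoxyphosphoryl)-3-methylbut-2-enoate
Product: 20 ethyl (2E,4E)-5-[ring A]-3-methylpenta-2,4-dienoate (C15 ester; ring A = (3S,5R,6R)-3-(tert-butyldimethylsilyloxy)-5,6-dihydroxy ring), via lithiated phosphonate 19 (not isolated)
Conditions: 18 (slight excess over base), n-BuLi, THF, 0 °C; then 17, 0 °C to rt
Reagents that add atoms: phosphonate 18, CCOC(=O)/C=C(\C)CP(=O)(OCC)OCC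
Why: Horner–Wadsworth–Emmons olefination gives the E C7=C8 bond under thermodynamic control, and the lithium counter-ion can chelate the α-hydroxy aldehyde and so assist addition to the hindered carbonyl. The stabilised carbanion is too weak a base to deprotonate the tertiary hydroxyls, and no free strong base remains that could trigger an α-ketol shift or retro-aldol cleavage. Any 9Z isomer is removed by chromatography.

Step 11
Reactants: 20
Product: 21 C15 triol, (2E,4E)-5-[ring A]-3-methylpenta-2,4-dien-1-ol
Conditions: iBu2AlH (excess), CH2Cl2, −78 °C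
Reagents that add atoms: none
Why: Aluminium hydride 1,2-reduction of the dienoate to the primary allylic alcohol; the hydroxyls only consume extra hydride.

Step 12
Reactants: 21; 22 carbon tetrabromide; 23 triphenylphosphine
Product: 25 ring-A C15 triphenylphosphonium bromide, via C15 allylic bromide 24 (not isolated)
Conditions: CBr4, PPh3, NaHCO3, CH2Cl2, 0 °C; then PPh3, rt
Reagents that add atoms: carbon tetrabromide 22, BrC(Br)(Br)Br; triphenylphosphine 23, c1ccc(cc1)P(c1ccccc1)c1ccccc1
Why: Appel bromination of the primary allylic alcohol followed by quaternisation of the reactive dienyl bromide in the same flask. The conditions are neutral, which matters because acid (as in the usual phosphine hydrobromide method) would ionise the tertiary allylic C6–OH. The hindered tertiary hydroxyls do not react.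

Step 13
Reactants: 10; 11 tert-butyl hydroperoxide
Product: 26 C10 anti-epoxy alcohol, (3S,5R,6R), oxirane oxygen trans to the C3 silyloxy group
Conditions: Ti(OiPr)4, D-(−)-diethyl tartrate, tBuOOH, 4 Å sieves, CH2Cl2, −20 °C
Reagents that add atoms: tert-butyl hydroperoxide 11, CC(C)(C)OO
Why: Sharpless asymmetric epoxidation with the enantiomeric tartrate delivers oxygen to the other face; this sets C5' with its oxygen trans to the C3' oxygen.

Step 14
Reactants: 26
Product: 27 C10 anti-epoxy aldehyde, (3S,5R,6S)
Conditions: SO3·pyridine, DMSO, iPr2NEt, CH2Cl2, 0 °C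
Reagents that add atoms: none
Why: Parikh–Doering oxidation of a primary alcohol; the non-enolisable epoxy aldehyde is configurationally safe.

Step 15
Reactants: 27; 18 ethyl (E)-4-(diethoxyphosphoryl)-3-methylbut-2-enoate
Product: 29 ethyl (2E,4E)-5-[(3S,5R,6S)-epoxy ring]-3-methylpenta-2,4-dienoate, via sodiated phosphonate 28 (not isolated)
Conditions: 18, NaH, THF, 0 °C; then 27, 0 °C to rt
Reagents that add atoms: phosphonate 18, CCOC(=O)/C=C(\C)CP(=O)(OCC)OCC
Why: Horner–Wadsworth–Emmons olefination gives the E C7'=C8' bond; the electron-poor dienoate keeps the vinyl oxirane stable. The substrate has no acidic hydroxyl, so the carbanion is made irreversibly with NaH, and the sodium counter-ion is a weaker Lewis acid than lithium toward the α,β-epoxy aldehyde, which makes oxirane opening or a 1,2-shift less likely.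

Step 16
Reactants: 29
Product: 30 (2E,4E)-5-[(3S,5R,6S)-epoxy ring]-3-methylpenta-2,4-dien-1-ol
Conditions: iBu2AlH, CH2Cl2, −78 °C
Reagents that add atoms: none
Why: Ester reduction at low temperature, where the oxirane is not opened; the now electron-rich diene prepares the oxirane for ionisation.

Step 17
Reactants: 30
Product: 31 furanoid C15 alcohol, (E)-3-[(3S,5R,8S)-furanoid bicycle]but-2-en-1-ol
Conditions: camphorsulfonic acid (cat.), CH2Cl2, −20 to 0 °C; Et3N quench
Reagents that add atoms: none
Why: Acid-catalysed epoxide–furanoid rearrangement: C6'–O heterolysis gives a pentadienyl cation with no ring β-hydrogen, and the oxygen that stays on C5' (retention) recloses on C8' to form ring C (5-membered) and C6'=C7'. The face of C8' is poorly differentiated, so the (8'R)-epimer is expected alongside; 31 is isolated by chromatography, and the epimer-rich remainder can be returned to the same acid, which re-ionises the C8'–O bond and redistributes the two epimers.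

Step 18
Reactants: 31; 22 carbon tetrabromide; 23 triphenylphosphine
Product: 33 furanoid C15 triphenylphosphonium bromide, via furanoid allylic bromide 32 (not isolated)
Conditions: CBr4, PPh3, NaHCO3, CH2Cl2, 0 °C; then PPh3, rt
Reagents that add atoms: carbon tetrabromide 22, BrC(Br)(Br)Br; triphenylphosphine 23, c1ccc(cc1)P(c1ccccc1)c1ccccc1
Why: Appel bromination and quaternisation under buffered, acid-free conditions, so the separated C8' configuration is not re-equilibrated.

Step 19
Reactants: 33; 34 (2E,4E,6E)-2,7-dimethylocta-2,4,6-trienedial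
Product: 35 furanoid C25 aldehyde (all-E, CHO = C12)
Conditions: 34 (3 equiv), NaOMe, MeOH/CH2Cl2, 0 °C to rt, dark
Reagents that add atoms: none
Why: Wittig olefination forms C11'=C12'; excess dialdehyde and the lower electrophilicity of the product aldehyde favour mono-condensation. The Z isomer at the new bond is strained and equilibrates to E on standing or gentle warming.

Step 20
Reactants: 25; 35
Product: 36 3,3'-bis-TBS ether of the target
Conditions: NaOMe, MeOH/CH2Cl2, rt, argon, dark; then EtOAc, 60 °C
Reagents that add atoms: none
Why: Wittig olefination forms C11=C12 and completes the C40 skeleton. Ylide formation needs only methoxide, so the tertiary hydroxyls and C8' are untouched; the thermal hold returns the hindered 11Z isomer to all-E.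

Step 21
Reactants: 36
Product: 37 (3S,5R,6R,3'S,5'R,8'S)-5',8'-epoxy-5,6,5',8'-tetrahydro-β,β-carotene-3,5,6,3'-tetrol (target)
Conditions: Bu4NF, THF, rt, dark
Reagents that add atoms: none
Why: Fluoride desilylation of two secondary silyl ethers; no acid is present, so the C6 carbinol, ring C and the polyene are not disturbed.

## Compound list

1 | (4R,6R)-4-hydroxy-2,2,6-trimethylcyclohexanone | O=C1C(C)(C)C[C@H](O)C[C@H]1C | starting material
2 | tert-butyldimethylsilyl chloride | CC(C)(C)[Si](C)(C)Cl | starting material
3 | (4R,6R)-4-(tert-butyldimethylsilyloxy)-2,2,6-trimethylcyclohexanone | O=C1C(C)(C)C[C@H](O[Si](C)(C)C(C)(C)C)C[C@H]1C | intermediate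
4 | N-phenylbis(trifluoromethanesulfonimide) | O=S(=O)(N(c1ccccc1)S(=O)(=O)C(F)(F)F)C(F)(F)F | starting material
5 | lithium (4R)-4-(tert-butyldimethylsilyloxy)-2,6,6-trimethylcyclohex-1-en-1-olate | [Li]OC1=C(C)C[C@@H](O[Si](C)(C)C(C)(C)C)CC1(C)C | intermediate
6 | (4R)-4-(tert-butyldimethylsilyloxy)-2,6,6-trimethylcyclohex-1-en-1-yl trifluoromethanesulfonate | O=S(=O)(OC1=C(C)C[C@@H](O[Si](C)(C)C(C)(C)C)CC1(C)C)C(F)(F)F | intermediate
7 | carbon monoxide | [C-]#[O+] | starting material
8 | methanol | CO | starting material
9 | methyl (4R)-4-(tert-butyldimethylsilyloxy)-2,6,6-trimethylcyclohex-1-ene-1-carboxylate | COC(=O)C1=C(C)C[C@@H](O[Si](C)(C)C(C)(C)C)CC1(C)C | intermediate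
10 | [(4R)-4-(tert-butyldimethylsilyloxy)-2,6,6-trimethylcyclohex-1-en-1-yl]methanol | OCC1=C(C)C[C@@H](O[Si](C)(C)C(C)(C)C)CC1(C)C | intermediate
11 | tert-butyl hydroperoxide | CC(C)(C)OO | starting material
12 | C10 syn-epoxy alcohol, (3S,5S,6S), oxirane oxygen cis to the C3 silyloxy group | OC[C@@]12O[C@@]2(C)C[C@@H](O[Si](C)(C)C(C)(C)C)CC1(C)C | intermediate
13 | di-tert-butyl dicarbonate | CC(C)(C)OC(=O)OC(=O)OC(C)(C)C | starting material
14 | C7 tert-butyl carbonate of the syn-epoxide, (3S,5S,6S) | CC(C)(C)OC(=O)OC[C@@]12O[C@@]2(C)C[C@@H](O[Si](C)(C)C(C)(C)C)CC1(C)C | intermediate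
15 | cis-fused 5,7-cyclic carbonate with free 6-OH, (3S,5R,6S) | O=C1OC[C@@]2(O)C(C)(C)C[C@H](O[Si](C)(C)C(C)(C)C)C[C@@]2(C)O1 | intermediate
16 | (3S,5R,6S)-3-(tert-butyldimethylsilyloxy)-5,6,7-triol | OC[C@@]1(O)C(C)(C)C[C@H](O[Si](C)(C)C(C)(C)C)C[C@@]1(C)O | intermediate
17 | (3S,5R,6R)-3-(tert-butyldimethylsilyloxy)-5,6-dihydroxy C10 aldehyde | O=C[C@@]1(O)C(C)(C)C[C@H](O[Si](C)(C)C(C)(C)C)C[C@@]1(C)O | intermediate
18 | ethyl (E)-4-(diethoxyphosphoryl)-3-methylbut-2-enoate | CCOC(=O)/C=C(\C)CP(=O)(OCC)OCC | starting material
19 | lithiated phosphonate (lithium salt of the γ-carbanion of 18) | [Li+].CCOC(=O)/C=C(\C)[CH-]P(=O)(OCC)OCC | intermediate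
20 | ring-A C15 ester, ethyl (2E,4E)-5-[(3S,5R,6R)-ring A]-3-methylpenta-2,4-dienoate | CCOC(=O)/C=C(C)/C=C/[C@@]1(O)C(C)(C)C[C@H](O[Si](C)(C)C(C)(C)C)C[C@@]1(C)O | intermediate
21 | ring-A C15 triol, (2E,4E)-5-[(3S,5R,6R)-ring A]-3-methylpenta-2,4-dien-1-ol | OC/C=C(C)/C=C/[C@@]1(O)C(C)(C)C[C@H](O[Si](C)(C)C(C)(C)C)C[C@@]1(C)O | intermediate
22 | carbon tetrabromide | BrC(Br)(Br)Br | starting material
23 | triphenylphosphine | c1ccc(cc1)P(c1ccccc1)c1ccccc1 | starting material
24 | ring-A C15 allylic bromide | BrC/C=C(C)/C=C/[C@@]1(O)C(C)(C)C[C@H](O[Si](C)(C)C(C)(C)C)C[C@@]1(C)O | intermediate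
25 | ring-A C15 triphenylphosphonium bromide | [Br-].c1ccc(cc1)[P+](c1ccccc1)(c1ccccc1)C/C=C(C)/C=C/[C@@]1(O)C(C)(C)C[C@H](O[Si](C)(C)C(C)(C)C)C[C@@]1(C)O | intermediate
26 | C10 anti-epoxy alcohol, (3S,5R,6R), oxirane oxygen trans to the C3 silyloxy group | OC[C@]12O[C@]2(C)C[C@@H](O[Si](C)(C)C(C)(C)C)CC1(C)C | intermediate
27 | C10 anti-epoxy aldehyde, (3S,5R,6S) | O=C[C@]12O[C@]2(C)C[C@@H](O[Si](C)(C)C(C)(C)C)CC1(C)C | intermediate
28 | sodiated phosphonate (sodium salt of the γ-carbanion of 18) | [Na+].CCOC(=O)/C=C(\C)[CH-]P(=O)(OCC)OCC | intermediate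
29 | C15 epoxy dienoate, (3S,5R,6S), 7E,9E | CCOC(=O)/C=C(C)/C=C/[C@]12O[C@]2(C)C[C@@H](O[Si](C)(C)C(C)(C)C)CC1(C)C | intermediate
30 | C15 epoxy dienol, (3S,5R,6S), 7E,9E | OC/C=C(C)/C=C/[C@]12O[C@]2(C)C[C@@H](O[Si](C)(C)C(C)(C)C)CC1(C)C | intermediate
31 | furanoid C15 alcohol, (3S,5R,8S), 9E | OC/C=C(\C)[C@@H]1C=C2C(C)(C)C[C@H](O[Si](C)(C)C(C)(C)C)C[C@@]2(C)O1 | intermediate
32 | furanoid C15 allylic bromide, (3S,5R,8S) | BrC/C=C(\C)[C@@H]1C=C2C(C)(C)C[C@H](O[Si](C)(C)C(C)(C)C)C[C@@]2(C)O1 | intermediate
33 | furanoid C15 triphenylphosphonium bromide, (3S,5R,8S) | [Br-].c1ccc(cc1)[P+](c1ccccc1)(c1ccccc1)C/C=C(\C)[C@@H]1C=C2C(C)(C)C[C@H](O[Si](C)(C)C(C)(C)C)C[C@@]2(C)O1 | intermediate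
34 | (2E,4E,6E)-2,7-dimethylocta-2,4,6-trienedial | O=C/C(C)=C/C=C/C=C(C)/C=O | starting material
35 | furanoid C25 aldehyde, all-E, (3'S,5'R,8'S), CHO = C12 | O=C/C(C)=C/C=C/C=C(C)/C=C/C=C(\C)[C@@H]1C=C2C(C)(C)C[C@H](O[Si](C)(C)C(C)(C)C)C[C@@]2(C)O1 | intermediate
36 | 3,3'-bis(tert-butyldimethylsilyl) ether of the target | CC(/C=C/C=C(C)/C=C/[C@@]1(O)C(C)(C)C[C@H](O[Si](C)(C)C(C)(C)C)C[C@@]1(C)O)=C\C=C\C=C(C)\C=C\C=C(/C)[C@@H]1C=C2C(C)(C)C[C@H](O[Si](C)(C)C(C)(C)C)C[C@@]2(C)O1 | intermediate
37 | (3S,5R,6R,3'S,5'R,8'S)-5',8'-epoxy-5,6,5',8'-tetrahydro-β,β-carotene-3,5,6,3'-tetrol | CC(/C=C/C=C(C)/C=C/[C@@]1(O)C(C)(C)C[C@H](O)C[C@@]1(C)O)=C\C=C\C=C(C)\C=C\C=C(/C)[C@@H]1C=C2C(C)(C)C[C@H](O)C[C@@]2(C)O1 | target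

## Step count and risks

Total: 21 steps. Longest linear sequence: 14 steps (steps 1–12, 20, 21). The ring-B/C branch is steps 13–19, starting from 10.

**Step 7 (key step).** The tethered oxygen may attack C6 and give the five-membered carbonate. The C5 cationoid centre may lose a proton or undergo a 1,2-shift (ring contraction). BF3 may also remove the silyl group at C3. Fallback, from 12 and back at 16: 12 is opened with benzoic acid under Ti(OiPr)4. The metal is chelated between O7 and the oxirane and steers the external carboxylate to the distal carbon C5 with inversion, giving the C5 benzoate F1. Methanolysis (K2CO3, MeOH) of F1 gives 16.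

**Step 17.** Facial selectivity at C8' is expected to be poor, so material throughput depends on separation and re-equilibration of the unwanted epimer. Prolonged acid contact could also ionise the primary allylic alcohol. Fallback, from 27 and back at 31:
- Ohira–Bestmann homologation (dimethyl (1-diazo-2-oxopropyl)phosphonate, K2CO3, MeOH) gives the ethynyl epoxide F2.
- Sonogashira coupling with (E)-3-iodobut-2-en-1-ol (PdCl2(PPh3)2, divalent palladium precatalyst, CuI, iPr2NH) gives the epoxy enynol F3.
- iBu2AlH bound to the oxirane oxygen delivers hydride to C8' on the same face (SN2'), giving the (6'R)-allenic diol F4.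
- Ph3PAuCl/AgBF4 (monovalent gold) makes the C5' hydroxyl add to C8' with axis-to-centre transfer, giving 31 as a single C8' epimer.

**Step 5.** Reagent control may not fully override the ring's own facial bias (mismatched double stereodifferentiation), and a tetrasubstituted alkene reacts slowly. Any 26 formed is not lost, since it feeds step 14. Fallback, from 10 and back at 14:
- Boc2O/DMAP gives the allylic carbonate F5.
- Bu4NF frees the C3 hydroxyl to give F6.
- VO(acac)2/tBuOOH epoxidises from the face of the homoallylic hydroxyl (substrate-directed, cis delivery) to give the syn-epoxy carbonate F7.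
- TBSCl/imidazole on F7 returns 14.

**Step 10.** Addition to the hindered aldehyde may be slow. Traces of strong base could set off an α-ketol shift or retro-aldol cleavage of the unprotected hydroxy aldehyde, and some 9Z isomer may form. Fallback, from 17 and back at 20: neutral Wittig reaction with the stabilised ylide Ph3P=CHC(O)CH3 (toluene, 90 °C, no base) gives the C13 enone F8. Horner–Wadsworth–Emmons reaction of F8 with triethyl phosphonoacetate (NaH, THF) then gives 20.

## Further compounds

F1 | step 7 | C5 benzoate of 16, (3S,5R,6S), free 6-OH and 7-OH | OC[C@@]1(O)C(C)(C)C[C@H](O[Si](C)(C)C(C)(C)C)C[C@@]1(C)OC(=O)c1ccccc1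
F2 | step 17 | ethynyl anti-epoxide (C7≡C8 on C6), (3S,5R) | C#C[C@]12O[C@]2(C)C[C@@H](O[Si](C)(C)C(C)(C)C)CC1(C)C
F3 | step 17 | C15 epoxy enynol, 9E | OC/C=C(\C)C#C[C@]12O[C@]2(C)C[C@@H](O[Si](C)(C)C(C)(C)C)CC1(C)C
F4 | step 17 | (3S,5R,6R)-allenic C15 diol, 9E | OC/C=C(\C)C=[C@@]=C1C(C)(C)C[C@H](O[Si](C)(C)C(C)(C)C)C[C@@]1(C)O
F5 | step 5 | tert-butyl carbonate of 10 | CC(C)(C)OC(=O)OCC1=C(C)C[C@@H](O[Si](C)(C)C(C)(C)C)CC1(C)C
F6 | step 5 | tert-butyl carbonate of the (4R)-4-hydroxy allylic alcohol | CC(C)(C)OC(=O)OCC1=C(C)C[C@@H](O)CC1(C)C
F7 | step 5 | syn-epoxy tert-butyl carbonate with free 3-OH | CC(C)(C)OC(=O)OC[C@@]12O[C@@]2(C)C[C@@H](O)CC1(C)C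
F8 | step 10 | C13 enone, (E)-4-[(3S,5R,6R)-ring A]but-3-en-2-one | CC(=O)/C=C/[C@@]1(O)C(C)(C)C[C@H](O[Si](C)(C)C(C)(C)C)C[C@@]1(C)O
A1 | alternative 1 | safranol TBS ether | CC1=C(CO[Si](C)(C)C(C)(C)C)C(C)(C)CC=C1
A2 | alternative 1 | C3,C6-endoperoxide | CC1=C[C@@H]2CC(C)(C)[C@@]1(CO[Si](C)(C)C(C)(C)C)OO2
A3 | alternative 2 | (6'R)-allenol bis-silyl ether | CC(C)(C)[Si](C)(C)OC/C=C(\C)C=[C@@]=C1C(C)(C)C[C@H](O[Si](C)(C)C(C)(C)C)C[C@@]1(C)O
A4 | alternative 2 | C15 furanoid bis-silyl ether | CC(C)(C)[Si](C)(C)OC/C=C(\C)[C@@H]1C=C2C(C)(C)C[C@H](O[Si](C)(C)C(C)(C)C)C[C@@]2(C)O1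
A5 | alternative 3 | silylated ring-A enyne | C#C/C=C/[C@@]1(O[Si](CC)(CC)CC)C(C)(C)C[C@H](O[Si](C)(C)C(C)(C)C)C[C@@]1(C)O[Si](CC)(CC)CC
A6 | alternative 3 | ethyl (2E,4E)-5-iodo-3-methylpenta-2,4-dienoate | CCOC(=O)/C=C(C)/C=C/I
A7 | alternative 3 | silylated ring-A C20 pentaenoate | CCOC(=O)/C=C(C)/C=C/C=C(C)/C=C/[C@@]1(O[Si](CC)(CC)CC)C(C)(C)C[C@H](O[Si](C)(C)C(C)(C)C)C[C@@]1(C)O[Si](CC)(CC)CC
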